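The runs come from a simulation with constants of no real substance, and the scatter is random.

At 10.0 min the dawn run still held 43.4 % of its electrophile, yet its target stood at 27.1 %, against 27.2 % at 4.00 min. We have to say what that means for four set-ups.

| flask | electrophile | nucleophile | free base | remark | time |
|---|---|---|---|---|---|
| dawn | 20 mM | 18 mM | 10 mM | run made earlier |  |
| autumn | 20 mM | 18 mM | 5 mM | run made earlier |  |
| Sunday's | 20 mM | 18.0 mM | 10.0 mM (fed, over 15.0 min) | all but free base at the start; free base goes in evenly over 15.0 min, the run ends at 15 min | 15 min |
| Saturday's | 20 mM | 18.0 mM | 10.0 mM | one stirred flow tank at steady state, fed with the mixture as stated, mean residence time 15 min |  |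
| Wednesday's | 20 mM | 18.0 mM | 10.0 mM | everything together in a closed stirred flask, run for 15 min | 15 min |
| Friday's | 20 mM (fed, over 15.0 min) | 18.0 mM | 10.0 mM | a stirred flask in which electrophile is dosed at a steady rate over 15.0 min without added volume, worked up at 15 min | 15 min |

dawn run (percent of the electrophile charged)

| time / min | target / % | electrophile / % |
|---|---|---|
| 0.667 | 10.0 | 88.6 |
| 1.50 | 18.8 | 79.2 |
| 4.00 | 27.2 | 60.3 |
| 10.0 | 27.1 | 43.4 |

autumn run (percent of the electrophile charged)

| time / s | target / % | electrophile / % |
|---|---|---|
| 10.0 | 1.9 | 96.2 |
| 15.0 | 5.2 | 95.3 |
| 40.0 | 9.8 | 88.2 |
| 90.0 | 19.7 | 77.6 |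

(readings scatter by 0.5 percentage points)

1. the set-up with the highest amount of target at the outlet or at the end, in percent of the electrophile put in ("none" if the first two lie within 2 percentage points) (Sunday's / Saturday's / Wednesday's / Friday's / none)
2. amount of target at the outlet or at the end, in percent of the electrophile put in, Sunday's
3. amount of target at the outlet or at the end, in percent of the electrophile put in, Saturday's
4. amount of target at the outlet or at the end, in percent of the electrophile put in, Wednesday's
5. amount of target at the outlet or at the end, in percent of the electrophile put in, Friday's

- percent here means electrophile units held: one side product counts as two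
- the stated concentrations are those of everything mixed, before any reaction; amounts are the same in each set-up
- candidate steps: electrophile + target -> side product; electrophile + nucleophile <-> acid set free + target; acid set free + free base <-> salt of the base; nucleophile + acid set free <-> protonated nucleophile
- the feed brings no volume worth counting
- the earlier runs were made in a closed, stirred flask

Electrophile and nucleophile give target and acid set free; electrophile and target give side product. So we count coupling turnover as target plus half the side product. In the dawn run it reads 33.5 % at 4.00 min and 41.8 % at 10.0 min.

Who takes the acid? We go two ways. By rate, the first reading, a turnover of 10.7 %, taken with mean concentrations, gives a coupling constant of 0.0107 mM⁻¹ min⁻¹. The slope between the last two readings, divided by that constant and the mean electrophile, then reads 2.52 mM of free nucleophile. By count, if the acid takes a second nucleophile, two are lost per turnover, which leaves 2.94 mM on average over that interval. If the free base took the acid, 10.5 mM would remain, more than the rate reading.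

So we trust two-for-one, which makes the nucleophile the limiting reagent. Half the nucleophile charge over the electrophile charge, 45.0 %, is the coupling ceiling: the turnover the nucleophile can pay for if the acid goes to nucleophile and not to free base. All four recipes share it, so we reckon Sunday's equal to Wednesday's and look for the gain in keeping turnover as target.

The forecast gives 24.5 % for Sunday's, 19 % for Saturday's, 24.8 % for Wednesday's and 27.5 % for Friday's, with Friday's best: “Dosing electrophile keeps it low while target builds”.

The flask gives 23.3 %, 19.0 %, 23.3 % and 28.5 % in that order, so Friday's is best.

    electrophile + target → side product (k = 5.53 L mol⁻¹ min⁻¹)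
    electrophile + nucleophile ⇌ acid set free + target (K = 2.16, k = 11.2 L mol⁻¹ min⁻¹)
    acid set free + free base ⇌ salt of the base, settled at all times (K = 130 L mol⁻¹)
    nucleophile + acid set free ⇌ protonated nucleophile, settled at all times (K = 1.40 × 10⁵ L mol⁻¹)

In Friday's, electrophile peaked at 10.3 mM, and at 7.50 min nucleophile stood at 56.8 % of its charge with side product at 2.83 %. By 15.0 min target had reached 28.5 %, a turnover of 38.4 %. Wednesday's ended at a turnover of 44.0 % against the ceiling of 45.0 %, with 8.58 mM of protonated nucleophile and free base at 98.7 % of its charge. A neighbour of Friday's with 4.5 mM of nucleophile has a ceiling of 11.3 %, reached a turnover of 10.8 %, and kept 85.0 % of its electrophile.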